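With the cyclohexene numbered C1 (quaternary; CO2H and 4-methylpent-3-enyl), C2, C3, C4=C5 (CH2OH on C5) and C6, a nine-carbon dienyl bridge (C7–C15) joins C6 to C2 and completes a twelve-membered ring through C1. The C4=C5 alkene flanked by the C1–C6 and C2–C3 bonds is a Diels–Alder retron, so cutting both bonds unravels the bicycle to an acyclic, achiral hexaene: a C3=C4–C5=C6 diene tethered through the bridge to a (Z)-C1=C2 α-alkyl enoate. One catalyst-controlled intramolecular [4+2] reaction closes both rings and sets C1, C2 and C6. The chain is built linearly from nerol by olefinations and cross-coupling.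

Key step: step 19

Assumption (chemistry): one enantiomer of the catalyst derived from α,α-diphenylprolinol is taken to shield the Si face of C1, and that one is meant; no validated facial model covers an α,β-dialkyl enoate.
Remark: atom labels C1–C15 in the Why lines are those of the first paragraph; the CHBr centres of 12 and 17, the oxirane centre of 13 and the α-carbon of 28 are racemic and are destroyed later.

Step 1
Reactants: 1 nerol
Product: 2 neryl bromide
Conditions: PBr3 (0.4 equiv), Et2O, −10 °C, dark; used crude
Reagents that add atoms: phosphorus tribromide, BrP(Br)Br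
Why: Bromide displaces the allylic phosphite ester in an SN2 substitution at low temperature, which keeps the (Z)-alkene and avoids allylic transposition.

Step 2
Reactants: 3 1-(trimethylsilyl)propyne + 2 neryl bromide
Product: 5 trimethylsilyl dienyne, via 3-lithio-1-(trimethylsilyl)propyne 4 (not isolated)
Conditions: n-BuLi, THF, −78 to −20 °C; then 2, −78 °C to rt
Reagents that add atoms: none
Why: Propargylic lithiation followed by SN2 alkylation of the primary allylic bromide, in which the silyl group blocks the acetylenic position and steers bond formation to the propargylic rather than the allenic carbon.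

Step 3
Reactants: 5 trimethylsilyl dienyne
Product: 6 (5Z)-6,10-dimethylundeca-5,9-dien-1-yne
Conditions: K2CO3 (0.2 equiv), MeOH, rt
Reagents that add atoms: none
Why: Base-catalysed methanolysis of the alkynyl C–Si bond (protodesilylation) frees the terminal alkyne without touching the alkenes.

Step 4
Reactants: 6 (5Z)-6,10-dimethylundeca-5,9-dien-1-yne + 7 ethylene oxide
Product: 10 (3E,7Z)-homofarnesol, via alkenyldimethylalane 8 (not isolated), via lithium alkenylalanate 9 (not isolated)
Conditions: AlMe3 (2 equiv), Cp2ZrCl2 (0.25 equiv), CH2Cl2, 0 °C to rt; volatiles removed; n-BuLi, hexane–THF, −78 °C; 7, −78 to 0 °C; dilute HCl work-up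
Reagents that add atoms: trimethylaluminium, C[Al](C)C
Why: Zirconium-catalysed Negishi carboalumination adds methyl and aluminium syn with methyl on the internal carbon, and the derived alanate opens the epoxide with retention at the alkenyl carbon, so the new trisubstituted alkene is (E).

Step 5
Reactants: 10 (3E,7Z)-homofarnesol
Product: 11 homofarnesyl tert-butyldimethylsilyl ether
Conditions: t-BuMe2SiCl, imidazole, CH2Cl2, rt
Reagents that add atoms: tert-butyldimethylsilyl chloride, CC(C)(C)[Si](C)(C)Cl
Why: Imidazole-mediated silylation of the primary alcohol masks the hydroxyl during the oxidative shortening of the chain.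

Step 6
Reactants: 11 homofarnesyl tert-butyldimethylsilyl ether
Product: 12 terminal bromohydrin
Conditions: N-bromosuccinimide (1.05 equiv), THF–H2O, 0 °C
Reagents that add atoms: N-bromosuccinimide, O=C1CCC(=O)N1Br; water, O
Why: Bromohydrin formation (bromonium ion opened by water at the tertiary carbon) takes place preferentially at the terminal isopropylidene, the most exposed alkene of the chain coiled in aqueous medium, and the racemic CHBr centre is removed in step 8.

Step 7
Reactants: 12 terminal bromohydrin
Product: 13 terminal epoxide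
Conditions: K2CO3, MeOH, rt
Reagents that add atoms: none
Why: Intramolecular Williamson etherification (SN2 displacement of bromide by the neighbouring alkoxide) closes the oxirane.

Step 8
Reactants: 13 terminal epoxide
Product: 14 trisnor aldehyde silyl ether
Conditions: H5IO6 (1.2 equiv), THF–Et2O, 0 °C, short reaction time
Reagents that add atoms: none
Why: Periodic acid opens the epoxide to the glycol with water entering at the tertiary carbon and cleaves it in the same flask (glycol cleavage), releasing acetone and leaving the aldehyde that keeps the former epoxide oxygen, while the silyl ether tolerates the brief cold exposure.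

Step 9
Reactants: 15 methyl bis(2,2,2-trifluoroethyl)phosphonoacetate
Product: 16 dibromophosphonoacetate
Conditions: Br2, aq. NaOH (NaOBr formed in the flask), 0 °C
Reagents that add atoms: bromine, BrBr
Why: Electrophilic bromination of the doubly activated methylene by hypobromite is driven to the dibromide, which avoids mixtures of mono- and dibromide.

Step 10
Reactants: 16 dibromophosphonoacetate
Product: 17 bromophosphonoacetate
Conditions: SnCl2·2H2O, EtOH–H2O, 0 °C
Reagents that add atoms: none
Why: Divalent tin removes one positive bromine in a halophilic two-electron reduction and the stabilised carbanion is protonated, so the reduction stops at the monobromide.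

Step 11
Reactants: 14 trisnor aldehyde silyl ether + 17 bromophosphonoacetate
Product: 19 (E)-α-bromo enoate, via potassium bromophosphonate carbanion 18 (not isolated)
Conditions: 17, KOt-Bu, 18-crown-6, THF, −78 °C; then 14
Reagents that add atoms: none
Why: Horner–Wadsworth–Emmons olefination with the electron-poor trifluoroethyl phosphonate under dissociating conditions eliminates rapidly from the kinetic adduct and places the chain cis to the ester, which is the (E)-isomer because bromine outranks the ester.

Step 12
Reactants: 19 (E)-α-bromo enoate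
Product: 20 (E)-2-bromoallylic alcohol
Conditions: i-Bu2AlH (2.2 equiv), CH2Cl2, −78 °C; aq. KNaC4H4O6 (potassium sodium tartrate) work-up
Reagents that add atoms: none
Why: Hydride 1,2-reduction of the ester at low temperature gives the allylic alcohol and leaves the vinyl bromide, the silyl ether and the alkene geometry untouched.

Step 13
Reactants: 20 (E)-2-bromoallylic alcohol
Product: 21 bromoallyl tert-butyldiphenylsilyl ether
Conditions: t-BuPh2SiCl, imidazole, CH2Cl2, rt
Reagents that add atoms: tert-butyldiphenylsilyl chloride, CC(C)(C)[Si](Cl)(c1ccccc1)c1ccccc1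
Why: Imidazole-mediated silylation installs a bulky, weakly Lewis-basic ether that outlasts the later selective desilylation and the Lewis acid step.

Step 14
Reactants: 21 bromoallyl tert-butyldiphenylsilyl ether + 22 tributyl(vinyl)stannane
Product: 23 dienyl bis-silyl ether
Conditions: Pd(PPh3)4 (5 mol%), toluene, 90 °C, BHT (catalytic)
Reagents that add atoms: none
Why: Stille coupling (oxidative addition of zerovalent palladium into the C–Br bond, transmetalation from tin, reductive elimination) proceeds with retention, so the vinyl group ends trans to the chain and C7 sits in the outside position of the diene at C6.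

Step 15
Reactants: 23 dienyl bis-silyl ether
Product: 24 dienyl tetraenol
Conditions: pyridinium p-toluenesulfonate (0.2 equiv), MeOH–CH2Cl2, rt
Reagents that add atoms: none
Why: Acid-catalysed methanolysis removes the primary tert-butyldimethylsilyl ether far faster than the bulkier tert-butyldiphenylsilyl ether, and the acid is too weak to protonate the diene.

Step 16
Reactants: 24 dienyl tetraenol
Product: 25 dienyl tetraenal
Conditions: Dess–Martin periodinane, NaHCO3, CH2Cl2, 0 °C; used at once
Reagents that add atoms: none
Why: Dess–Martin oxidation under buffered, nearly neutral conditions stops at the aldehyde and leaves the β,γ-alkene out of conjugation.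

Step 17
Reactants: 15 methyl bis(2,2,2-trifluoroethyl)phosphonoacetate + 26 5-bromo-2-methylpent-2-ene
Product: 28 α-(4-methylpent-3-enyl) phosphonoacetate, via sodium phosphonoacetate carbanion 27 (not isolated)
Conditions: 15 (1.5 equiv), NaH, DMF, 0 °C; then 26, NaI (0.1 equiv), 50 °C
Reagents that add atoms: none
Why: SN2 C-alkylation of the stabilised phosphonate carbanion, assisted by iodide formed in a Finkelstein exchange, with excess phosphonate to suppress a second alkylation.

Step 18
Reactants: 25 dienyl tetraenal + 28 α-(4-methylpent-3-enyl) phosphonoacetate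
Product: 30 acyclic hexaene (Z)-ester, via potassium alkylphosphonate carbanion 29 (not isolated)
Conditions: 28, KN(SiMe3)2, 18-crown-6, THF, −78 °C; then 25
Reagents that add atoms: none
Why: Still–Gennari olefination eliminates irreversibly from the kinetic adduct and gives the trisubstituted enoate with the ester cis to the chain, that is (Z), while the weakly basic phosphonate anion at −78 °C spares the enolisable β,γ-unsaturated aldehyde.

Step 19
Reactants: 30 acyclic hexaene (Z)-ester
Product: 31 bicyclo[9.3.1] cycloadduct
Conditions: 3,3-diphenyl-1-(2-methylphenyl)tetrahydro-1H,3H-pyrrolo[1,2-c][1,3,2]oxazaborole (0.30 equiv, enantiomer chosen for the configuration of 31), AlBr3 (0.25 equiv), CH2Cl2, −40 to −20 °C, syringe-pump addition of 30 to 2 mM final concentration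
Reagents that add atoms: none
Why: Proposed new method: the cationic boron Lewis acid binds the ester carbonyl of 30, lowers the LUMO of the C1=C2 enoate and triggers a concerted, asynchronous intramolecular Diels–Alder reaction in which the unsubstituted diene terminus C3 bonds to the β-carbon C2 slightly ahead of C6 to C1; the closest known reaction types are Lewis-acid-promoted macrocyclising intramolecular Diels–Alder reactions of tethered diene enoates and oxazaborolidinium-catalysed enantioselective Diels–Alder reactions of enoates, which have not been combined in a bridging twelve-membered closure. The cyclohexene closes as the [4+2] ring, and the twelve-membered ring closes in the same event in the bridged (1,3) mode because the nine-atom tether joins C6 to C2 while C6 bonds to C1. The C1/C2 relation is set by suprafacial addition to the (Z)-enoate (ester cis to the bridge), C6 by the (E)-diene terminus reacting through the transition state with ester and tether exo and the 4-methylpentenyl group endo, and the absolute configuration of all three by the catalyst, which must leave the Re face of C1 open to C6. The step needs bridged regiochemistry, exo topology and one dienophile face: the first is favoured by the 1-alkyl polarisation of the diene and by the tighter eleven-membered ring of the fused mode, the second by the α-alkyl group and the outside position of C7 on C6, and the third rests on the catalyst alone since 30 has no stereocentre. High dilution and slow addition suppress intermolecular cycloaddition.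

Step 20
Reactants: 31 bicyclo[9.3.1] cycloadduct
Product: 32 hydroxy methyl ester
Conditions: Bu4NF, THF, 0 °C to rt
Reagents that add atoms: none
Why: Fluoride-induced cleavage of the Si–O bond (desilylation) frees the allylic alcohol, and lactonisation onto the C1 ester is blocked because it would place the C4=C5 alkene at a bridgehead.

Step 21
Reactants: 32 hydroxy methyl ester
Product: 33 target acid CNP0267152.2
Conditions: NaSEt (5 equiv), degassed DMF, 90 °C; then 1 M HCl, 0 °C
Reagents that add atoms: none
Why: The thiolate attacks the ester methyl group in an SN2 O-dealkylation, which bypasses the shielded carbonyl of the quaternary ester, and no stereocentre can epimerise because C1 bears no hydrogen.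

Compound list
1 | nerol, (2Z)-3,7-dimethylocta-2,6-dien-1-ol | CC(C)=CCC/C(C)=C\CO | starting material
2 | neryl bromide, (2Z)-1-bromo-3,7-dimethylocta-2,6-diene | CC(C)=CCC/C(C)=C\CBr | intermediate
3 | 1-(trimethylsilyl)propyne | CC#C[Si](C)(C)C | starting material
4 | 3-lithio-1-(trimethylsilyl)propyne (not isolated) | [Li]CC#C[Si](C)(C)C | intermediate
5 | trimethyl[(5Z)-6,10-dimethylundeca-5,9-dien-1-yn-1-yl]silane | C[Si](C)(C)C#CCC/C=C(C)\CCC=C(C)C | intermediate
6 | (5Z)-6,10-dimethylundeca-5,9-dien-1-yne | C#CCC/C=C(C)\CCC=C(C)C | intermediate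
7 | ethylene oxide (oxirane) | C1CO1 | starting material
8 | dimethyl[(1E,5Z)-2,6,10-trimethylundeca-1,5,9-trien-1-yl]alane (not isolated) | C[Al](C)/C=C(C)/CC/C=C(C)\CCC=C(C)C | intermediate
9 | lithium butyl(dimethyl)[(1E,5Z)-2,6,10-trimethylundeca-1,5,9-trien-1-yl]aluminate (not isolated) | [Li+].CCCC[Al-](C)(C)/C=C(C)/CC/C=C(C)\CCC=C(C)C | intermediate
10 | (3E,7Z)-homofarnesol, (3E,7Z)-4,8,12-trimethyltrideca-3,7,11-trien-1-ol | CC(C)=CCC/C(C)=C\CC/C(C)=C/CCO | intermediate
11 | tert-butyldimethyl{[(3E,7Z)-4,8,12-trimethyltrideca-3,7,11-trien-1-yl]oxy}silane | CC(C)=CCC/C(C)=C\CC/C(C)=C/CCO[Si](C)(C)C(C)(C)C | intermediate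
12 | (6Z,10E)-3-bromo-13-[(tert-butyldimethylsilyl)oxy]-2,6,10-trimethyltrideca-6,10-dien-2-ol (racemic at C3) | CC(C)(O)C(Br)CC/C(C)=C\CC/C(C)=C/CCO[Si](C)(C)C(C)(C)C | intermediate
13 | tert-butyl{[(3E,7Z)-10-(3,3-dimethyloxiran-2-yl)-4,8-dimethyldeca-3,7-dien-1-yl]oxy}dimethylsilane (racemic) | CC1(C)OC1CC/C(C)=C\CC/C(C)=C/CCO[Si](C)(C)C(C)(C)C | intermediate
14 | (4Z,8E)-11-[(tert-butyldimethylsilyl)oxy]-4,8-dimethylundeca-4,8-dienal | O=CCC/C(C)=C\CC/C(C)=C/CCO[Si](C)(C)C(C)(C)C | intermediate
15 | methyl bis(2,2,2-trifluoroethyl)phosphonoacetate | COC(=O)CP(=O)(OCC(F)(F)F)OCC(F)(F)F | starting material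
16 | methyl dibromo[bis(2,2,2-trifluoroethoxy)phosphoryl]acetate | COC(=O)C(Br)(Br)P(=O)(OCC(F)(F)F)OCC(F)(F)F | intermediate
17 | methyl bromo[bis(2,2,2-trifluoroethoxy)phosphoryl]acetate (racemic) | COC(=O)C(Br)P(=O)(OCC(F)(F)F)OCC(F)(F)F | intermediate
18 | potassium salt of the carbanion of 17 (not isolated) | [K+].COC(=O)[C-](Br)P(=O)(OCC(F)(F)F)OCC(F)(F)F | intermediate
19 | methyl (2E,6Z,10E)-2-bromo-13-[(tert-butyldimethylsilyl)oxy]-6,10-dimethyltrideca-2,6,10-trienoate | COC(=O)/C(Br)=C\CC/C(C)=C\CC/C(C)=C/CCO[Si](C)(C)C(C)(C)C | intermediate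
20 | (2E,6Z,10E)-2-bromo-13-[(tert-butyldimethylsilyl)oxy]-6,10-dimethyltrideca-2,6,10-trien-1-ol | OC/C(Br)=C\CC/C(C)=C\CC/C(C)=C/CCO[Si](C)(C)C(C)(C)C | intermediate
21 | (2E,6Z,10E)-2-bromo-1-[(tert-butyldiphenylsilyl)oxy]-13-[(tert-butyldimethylsilyl)oxy]-6,10-dimethyltrideca-2,6,10-triene | CC(C)(C)[Si](OC/C(Br)=C\CC/C(C)=C\CC/C(C)=C/CCO[Si](C)(C)C(C)(C)C)(c1ccccc1)c1ccccc1 | intermediate
22 | tributyl(vinyl)stannane | C=C[Sn](CCCC)(CCCC)CCCC | starting material
23 | (2Z,6Z,10E)-1-[(tert-butyldiphenylsilyl)oxy]-13-[(tert-butyldimethylsilyl)oxy]-2-ethenyl-6,10-dimethyltrideca-2,6,10-triene | C=C/C(CO[Si](c1ccccc1)(c1ccccc1)C(C)(C)C)=C/CC/C(C)=C\CC/C(C)=C/CCO[Si](C)(C)C(C)(C)C | intermediate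
24 | (3E,7Z,11Z)-12-{[(tert-butyldiphenylsilyl)oxy]methyl}-4,8-dimethyltetradeca-3,7,11,13-tetraen-1-ol | C=C/C(CO[Si](c1ccccc1)(c1ccccc1)C(C)(C)C)=C/CC/C(C)=C\CC/C(C)=C/CCO | intermediate
25 | (3E,7Z,11Z)-12-{[(tert-butyldiphenylsilyl)oxy]methyl}-4,8-dimethyltetradeca-3,7,11,13-tetraenal | C=C/C(CO[Si](c1ccccc1)(c1ccccc1)C(C)(C)C)=C/CC/C(C)=C\CC/C(C)=C/CC=O | intermediate
26 | 5-bromo-2-methylpent-2-ene | CC(C)=CCCBr | starting material
27 | sodium salt of the carbanion of 15 (not isolated) | [Na+].COC(=O)[CH-]P(=O)(OCC(F)(F)F)OCC(F)(F)F | intermediate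
28 | methyl 2-[bis(2,2,2-trifluoroethoxy)phosphoryl]-6-methylhept-5-enoate (racemic) | COC(=O)C(CCC=C(C)C)P(=O)(OCC(F)(F)F)OCC(F)(F)F | intermediate
29 | potassium salt of the carbanion of 28 (not isolated) | [K+].COC(=O)[C-](CCC=C(C)C)P(=O)(OCC(F)(F)F)OCC(F)(F)F | intermediate
30 | methyl (2Z,5E,9Z,13Z)-14-{[(tert-butyldiphenylsilyl)oxy]methyl}-6,10-dimethyl-2-(4-methylpent-3-en-1-yl)hexadeca-2,5,9,13,15-pentaenoate | C=C/C(CO[Si](c1ccccc1)(c1ccccc1)C(C)(C)C)=C/CC/C(C)=C\CC/C(C)=C/C/C=C(/CCC=C(C)C)C(=O)OC | intermediate
31 | methyl (1S,3E,7Z,11S,15S)-12-{[(tert-butyldiphenylsilyl)oxy]methyl}-4,8-dimethyl-15-(4-methylpent-3-en-1-yl)bicyclo[9.3.1]pentadeca-3,7,12-triene-15-carboxylate | CC(C)=CCC[C@]1(C(=O)OC)[C@@H]2CC=C(CO[Si](c3ccccc3)(c3ccccc3)C(C)(C)C)[C@@H]1CC/C(C)=C\CC/C(C)=C/C2 | intermediate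
32 | methyl (1S,3E,7Z,11S,15S)-12-(hydroxymethyl)-4,8-dimethyl-15-(4-methylpent-3-en-1-yl)bicyclo[9.3.1]pentadeca-3,7,12-triene-15-carboxylate | CC(C)=CCC[C@]1(C(=O)OC)[C@@H]2CC=C(CO)[C@@H]1CC/C(C)=C\CC/C(C)=C/C2 | intermediate
33 | (1S,3E,7Z,11S,15S)-12-(hydroxymethyl)-4,8-dimethyl-15-(4-methylpent-3-en-1-yl)bicyclo[9.3.1]pentadeca-3,7,12-triene-15-carboxylic acid, CNP0267152.2 (C1, C2 and C6 of the cyclohexene numbering are all S) | CC(C)=CCC[C@]1(C(=O)O)[C@@H]2CC=C(CO)[C@@H]1CC/C(C)=C\CC/C(C)=C/C2 | target

Total step count: 21.
Longest linear sequence: 18 steps from nerol (steps 1–8, 11–16 and 18–21); steps 9–10 and step 17 are side branches.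

Steps most likely to fail

1. Step 19 (labelled step). Risks:
- The trisubstituted enoate may be activated too weakly for the catalyst to turn over at high dilution.
- Facial or exo control may be poor.
- Closure may go in the fused orientation, since the C5 substituent polarises the diene against the C7 alkyl group.
- The Lewis acid may start cationic cyclisation of the trisubstituted alkenes.

Fallback, setting out from 30 and returning at 32: 30 is cyclised without a chiral catalyst, with Me2AlCl (1.1 equiv) in CH2Cl2 at 1 mM between −20 °C and rt or, if the Lewis acid attacks the alkenes, thermally in toluene at 170 °C with BHT. This known macrocyclising intramolecular Diels–Alder reaction should give 31 as the racemate, that is together with its mirror image, the ent-cycloadduct F1. Bu4NF in THF then gives 32 together with the ent-hydroxy ester F2. Acylation of the mixture with (1S)-camphanic chloride (O=C(Cl)[C@@]12CC[C@@](C)(C(=O)O1)C2(C)C; Et3N, DMAP, CH2Cl2) gives the (1S,4R)-camphanate of 32 F3 and the diastereomeric camphanate F4 derived from F2, which are separated by chromatography or crystallisation. K2CO3 in MeOH removes the camphanate from F3 and returns 32, from which step 21 follows.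

2. Step 18. Risks: the β,γ-unsaturated aldehyde may enolise, moving the C13=C14 alkene into conjugation, and the α-branched phosphonate may give eroded (Z)-selectivity.

Fallback, setting out from 25 and returning at 30: 25 is condensed with bromophosphonate 17 under the conditions of step 11 (KOt-Bu, 18-crown-6, THF, −78 °C), where the less basic and more reactive anion should give the (E)-α-bromo hexaenoate F5 with the chain again cis to the ester. Negishi coupling with (4-methylpent-3-enyl)zinc bromide F6 (from 26, Zn dust, LiCl, THF, 40 °C) under PdCl2(dppf) catalysis in THF at rt replaces bromine by the alkyl group with retention and gives 30.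

3. Step 17. Risks: C-alkylation of the weakly nucleophilic fluorinated phosphonate anion may be slow, with competing E2 elimination of the homoallylic bromide, a second alkylation and loss of trifluoroethoxide.

Fallback, setting out from 26 and returning at 28: commercial trimethyl phosphonoacetate (COC(=O)CP(=O)(OC)OC), a far better nucleophile, is alkylated with 26 (NaH, DMF, catalytic NaI, 50 °C) to methyl 2-(dimethoxyphosphoryl)-6-methylhept-5-enoate F7. Me3SiBr with pyridine in CH2Cl2 converts the two P–OMe groups selectively into the bis(trimethylsilyl) phosphonate F8 (McKenna reaction). (COCl)2 with catalytic DMF gives the phosphonic dichloride F9, and CF3CH2OH with i-Pr2NEt gives 28.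

Further compounds
F1 | step 19 | ent-cycloadduct, mirror image of 31 | CC(C)=CCC[C@@]1(C(=O)OC)[C@H]2CC=C(CO[Si](c3ccccc3)(c3ccccc3)C(C)(C)C)[C@H]1CC/C(C)=C\CC/C(C)=C/C2
F2 | step 19 | ent-hydroxy ester, mirror image of 32 | CC(C)=CCC[C@@]1(C(=O)OC)[C@H]2CC=C(CO)[C@H]1CC/C(C)=C\CC/C(C)=C/C2
F3 | step 19 | (1S,4R)-camphanate of 32 | CC(C)=CCC[C@]1(C(=O)OC)[C@@H]2CC=C(COC(=O)[C@@]34CC[C@@](C)(C(=O)O3)C4(C)C)[C@@H]1CC/C(C)=C\CC/C(C)=C/C2
F4 | step 19 | (1S,4R)-camphanate of F2 | CC(C)=CCC[C@@]1(C(=O)OC)[C@H]2CC=C(COC(=O)[C@@]34CC[C@@](C)(C(=O)O3)C4(C)C)[C@H]1CC/C(C)=C\CC/C(C)=C/C2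
F5 | step 18 | methyl (2E,5E,9Z,13Z)-2-bromo-14-{[(tert-butyldiphenylsilyl)oxy]methyl}-6,10-dimethylhexadeca-2,5,9,13,15-pentaenoate | C=C/C(CO[Si](c1ccccc1)(c1ccccc1)C(C)(C)C)=C/CC/C(C)=C\CC/C(C)=C/C/C=C(/Br)C(=O)OC
F6 | step 18 | (4-methylpent-3-enyl)zinc bromide | CC(C)=CCC[Zn]Br
F7 | step 17 | methyl 2-(dimethoxyphosphoryl)-6-methylhept-5-enoate | COC(=O)C(CCC=C(C)C)P(=O)(OC)OC
F8 | step 17 | methyl 2-[bis(trimethylsilyloxy)phosphoryl]-6-methylhept-5-enoate | COC(=O)C(CCC=C(C)C)P(=O)(O[Si](C)(C)C)O[Si](C)(C)C
F9 | step 17 | methyl 2-(dichlorophosphoryl)-6-methylhept-5-enoate | COC(=O)C(CCC=C(C)C)P(=O)(Cl)Cl
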